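## Retrosynthetic overview

1. Kuwanon E is a 5,7-dihydroxyflavanone whose only stereocenter is C2. The C2–O bond is disconnected to an enantioselective intramolecular 6-endo oxa-Michael cyclisation of 2,4,2',4',6'-pentahydroxy-5-geranylchalcone. This is the last step and the only ring-forming step.
2. The chalcone is disconnected by Claisen–Schmidt condensation into phloroacetophenone and 5-geranyl-2,4-dihydroxybenzaldehyde.
3. The aldehyde comes from a C5-selective Friedel–Crafts geranylation of 2,4-dihydroxybenzaldehyde with geraniol. Both aromatic rings are therefore fully assembled before the pyranone ring closes.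

Assumptions:
- The target SMILES encodes the natural (2S)-flavanone configuration (CIP assignment checked).
- The A ring of the chalcone is symmetric (2'-OH and 6'-OH are equivalent), so cyclisation has no regiochemical ambiguity.
- The 9-amino-9-deoxy-epi-cinchona squaramide 6 (made from quinine or quinidine in two steps, or bought as the amine) is used as the pseudo-enantiomer that furnishes (2S).

## Route

**Step 1**
Reactants: 1 (2,4-dihydroxybenzaldehyde); 2 (geraniol, (2E)-3,7-dimethylocta-2,6-dien-1-ol)
Product: 3 (5-geranyl-2,4-dihydroxybenzaldehyde)
Conditions: C6F5B(OH)2 (10 mol%), (CO2H)2 (10 mol%), MeNO2, 25 °C, 24 h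
Reagents that add atoms: none (geraniol is the reactant)
Why: This is a boronic acid/oxalic acid-catalysed dehydrative Friedel–Crafts allylation (SEAr). C5 is ortho to the 4-OH and para to the 2-OH, and it is the less hindered site, whereas C3 is flanked by two OH groups. The CHO group deactivates the ring, which limits bis-geranylation, and attack through the primary allylic terminus keeps the E-geranyl chain.

**Step 2**
Reactants: 3 (5-geranyl-2,4-dihydroxybenzaldehyde); 4 (2',4',6'-trihydroxyacetophenone, phloroacetophenone)
Product: 5 ((E)-2,4,2',4',6'-pentahydroxy-5-geranylchalcone)
Conditions: KOH (10 equiv), EtOH/H2O 3:1, N2, 0 °C to rt, 48 h; then cold 2 M HCl to pH 2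
Reagents that add atoms: none
Why: Claisen–Schmidt (aldol condensation) through the polyphenolate gives the E-enone. In strong base the chalcone is held as its stable phenolate, so any flavanone formed reopens. The cold acidic quench returns the open chalcone before 2'-OH cyclisation, which gives racemic flavanone at neutral to basic pH, can occur.

**Step 3**
Reactants: 5 (chalcone); 6 (9-amino(9-deoxy)-epi-quinine or -epi-quinidine 3,5-bis(trifluoromethyl)phenyl squaramide, 10 mol%, catalyst; the pseudo-enantiomer that gives the (2S) product)
Product: 7 (Kuwanon E, (2S)-5,7,2',4'-tetrahydroxy-5'-geranylflavanone)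
Conditions: 6 (10 mol%), MTBE/CH2Cl2 9:1 (0.02 M), 4 Å MS, 10 °C, 72 h
Reagents that add atoms: none (isomerisation; 6 is a catalyst)
Why: Proposed new method: a chalcone-isomerase-type enantioselective 6-endo oxa-Michael cyclisation without enzyme, on a fully unprotected pentahydroxychalcone whose acceptor terminus is an electron-rich 2,4-dihydroxyaryl group. The squaramide N–H groups bind the carbonyl/6'-OH cluster and hold the s-cis enone. The quinuclidine is a weak base that H-bonds the nucleophilic 2'-OH without fully ionising the polyphenol, which keeps the racemic background reaction low. The phenol is delivered to one enone face, setting C2 as (S) and giving the thermodynamically favoured 5-hydroxyflavanone. The closest known reaction type is cinchona-thiourea/squaramide-catalysed oxa-Michael cyclisation of 2'-hydroxyphenyl enones.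

## Consistency checks
- **Ring pattern:** the B ring in 3, 5 and 7 has C1' attached to the chain or C2, OH at 2' and 4', and geranyl at 5'. This matches the target SMILES.
- **Atom balance:** C7H6O3 + C10H18O → C17H22O3 + H2O; C17H22O3 + C8H8O4 → C25H28O6 (chalcone) + H2O; the chalcone isomerises to Kuwanon E, C25H28O6.
- **Functional-group survival:** the geranyl alkenes survive weak acid, KOH and weak amine base. Only C2 is a stereocenter. It is set in the final step, with no later manipulation and only neutral silica purification, so it is not scrambled.

## Compound list
1 | 2,4-dihydroxybenzaldehyde | O=Cc1ccc(O)cc1O | starting material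
2 | geraniol | CC(C)=CCC/C(C)=C/CO | starting material
3 | 5-geranyl-2,4-dihydroxybenzaldehyde | CC(C)=CCC/C(C)=C/Cc1cc(C=O)c(O)cc1O | intermediate
4 | 2',4',6'-trihydroxyacetophenone | CC(=O)c1c(O)cc(O)cc1O | starting material
5 | (E)-2,4,2',4',6'-pentahydroxy-5-geranylchalcone | CC(C)=CCC/C(C)=C/Cc1cc(/C=C/C(=O)c2c(O)cc(O)cc2O)c(O)cc1O | intermediate
6 | 9-amino(9-deoxy)-epi-quinine or -epi-quinidine 3,5-bis(trifluoromethyl)phenyl squaramide (catalyst; hand not drawn) | COc1ccc2nccc(C(NC3=C(Nc4cc(C(F)(F)F)cc(C(F)(F)F)c4)C(=O)C3=O)C3CC4CCN3CC4C=C)c2c1 | starting material (catalyst)
7 | Kuwanon E | CC(C)=CCC/C(C)=C/Cc1cc([C@@H]2CC(=O)c3c(O)cc(O)cc3O2)c(O)cc1O | target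

## Summary
Total steps: 3. Longest linear sequence: 3.

**Three steps most likely to fail**
1. **Step 3 (proposed new step).** The polyphenol may be ionised or bound by the catalyst, giving low ee or a racemic background reaction. The weakly basic amine may also racemise the 5-hydroxyflavanone by retro-oxa-Michael ring opening.
   - Fallback: cyclise 5 racemically with NaOAc in EtOH at reflux, then separate the enantiomers by semipreparative chiral HPLC (Chiralpak IA/IC). This uses known chemistry and changes the approach to resolution.
2. **Step 1.** The geranyl cation can isomerise or cyclise, and C3/C5 regioselectivity may be poor.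
   - Fallback: brominate 1 with NBS at C5 and protect the phenols as bis-MOM ethers. Then run a Miyaura borylation, a Pd-catalysed Suzuki allyl coupling with geranyl bromide (linear-selective, E retained), and a mild MOM removal (PPTS, t-BuOH).
3. **Step 2.** Condensation with an aldehyde deactivated as its phenolate, and with five free OH groups, gives low yield.
   - Fallback: use 2,4-bis-MOM aldehyde 3 and 2'-hydroxy-4',6'-bis-MOM-acetophenone with NaOH/EtOH, then carry the protected chalcone through step 3. Remove all MOM groups at the end with HCl/MeOH at 0 °C.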